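# Proposed synthesis of CNP0110777.0 (14) by oxidative C–H etherification at C7a

## The problem

Target 14 is a 2-aryl-3-methylbenzofuran. Its benzo ring (ring A) is substituted on every carbon but C4: C5 carries a methoxy group, C6 a free hydroxyl group and C7 an allyl group; C2 of the furan ring carries a 3,4,5-trimethoxyphenyl ring and C3 a methyl group. The molecule has no stereocentre, so no centre can steer another, and the difficulty is regiochemical: the substituents of ring A must come in the right order, and the furan oxygen must sit on the ring carbon next to the allyl-bearing one. Three groups limit the choice of reagents. The free phenol on a very electron-rich benzofuran is easily oxidised and must be masked in any oxidative step; the terminal alkene of the allyl group is lost to hydrogenation, moves into conjugation under strong base, and can add the neighbouring hydroxyl group under acid, so it should arrive last; and the four methyl ethers must survive whatever frees O6. Two features of the substitution pattern allow a short route. C7a is para to the C5 methoxy group and ortho to C3a, so in an open-chain 1,2-diarylpropan-1-one the ketone oxygen lies five atoms from an unsubstituted, methoxy-activated C–H position, and the O1–C7a bond can be made by oxidising ring A without a halogen. O6 is flanked by C5, blocked by methoxy, and C7, which carries hydrogen, so an allyl group placed on O6 can migrate only to C7.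

## Retrosynthesis

**C7–allyl bond.** The bond between C7 and the allyl CH2 of 14 is cut first, which leads back to allyl ether 12 through ortho-dienone 13 (Claisen rearrangement). A direct C-allylation or a cross-coupling would need a halogen or a metal at C7. The sigmatropic shift needs only heat, and its regiochemistry is enforced: C5 is blocked and the para carbon C3a is a ring-fusion atom. The precursor has one carbon substituent less on ring A. The forward step must run without acid, so that the new ortho-allylphenol does not cyclise.

**O6–allyl and O6–protecting group bonds.** Ether 12 comes from phenol 10 and allyl bromide 11. Phenol 10 comes from isopropyl ether 8 through aryloxydichloroborane 9. Isopropyl is preferred to benzyl because the step before it uses FeCl3, a Lewis acid that can strip benzyl ethers and would then oxidise the freed phenol. A secondary alkyl ether is inert to FeCl3 and is later cleaved by BCl3 under conditions that leave methyl ethers alone.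

**O1–C7a bond (key disconnection).** Opening the furan ring of 8 between O1 and C7a gives ketone 7, racemic 2-[3-methoxy-4-(propan-2-yloxy)phenyl]-1-(3,4,5-trimethoxyphenyl)propan-1-one. Cutting O1–C2 instead would need an ortho-oxygenated, fully substituted ring A built beforehand. Cutting at C7a with a halide leaving group would need an extra halogenation. The dehydrogenative version uses the C–H bond as it stands. Ketone 7 has no ring besides the two arenes, and its single stereocentre is erased in the closure. The forward reaction must oxidise the dialkoxyphenyl ring and not the trimethoxyphenyl ring, and close at the carbon para to methoxy. An extra acceptor on the α-carbon would bring the closure inside existing precedent, but it would have to be reduced to the methyl group afterwards. The plain ketone is kept, and the risk is covered by a halide-based fallback from the same compound.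

**Cα–aryl bond.** Ketone 7 is cut between the α-carbon and the dialkoxyphenyl ring into propiophenone 4 and aryl bromide 6, joined by palladium-catalysed enolate arylation. This joins two arenes of equal size in one step and puts the methyl group in place with the ketone. An acylation route would have to make a 2-arylpropanoic acid derivative first.

**Building blocks.** Ketone 4 comes from nitrile 1 and ethylmagnesium bromide 2 through ketimine salt 3, which gives the ketone oxidation level directly. Bromide 6 is the isopropyl ether of commercial 4-bromo-2-methoxyphenol 5.

## Roads not taken

**Alternative 1:** The cut goes through ring A itself. Cyclobutenone A2 would be assembled from a squaric ester by adding the allyl, methoxy and dienyl units in turn. On heating, A2 opens to a dienylketene; 6π electrocyclisation forms C3a–C7a, and enolisation gives phenol A1. In A1 the allyl, isopropoxy, methoxy and styryl groups already stand in their final order. Oxidative closure of the phenol oxygen onto the stilbene double bond (O1–C2) and removal of the isopropyl group would finish the synthesis.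
- Merits: every position of ring A is fixed by the order of additions and not by directing effects. The thermal ring expansion is established for this compound class, which the key step of the chosen plan is not.
- Weak points: ring A is a guaiacol with one carbon substituent and can be bought in that form, so building it from a four-carbon unit spends many low-temperature organometallic steps on it. The (1E,3E)-dienyl nucleophile carrying the trimethoxyphenyl ring needs its own synthesis. After A1, two more steps remain, one of them an oxidation next to an allyl group.
- Comparison: this road is more certain in regiochemistry but roughly twice as long. The chosen plan sets against it seven steps from commercial arenes and two regiochemical decisions secured by the substitution pattern.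

**Alternative 2:** The C3–C3a and O1–C2 bonds are cut together. Acid ionises quinone monoketal A4 to a methoxy-stabilised cation, which adds to the alkene of (E)-isoelemicin A5. Capture of the benzylic cation by the carbonyl oxygen gives dihydrobenzofuranone A3. A Cope shift then moves the angular allyl group from C3a to C7 and aromatises ring A to dihydrobenzofuran A6, which must be dehydrogenated across C2–C3.
- Merits: two bonds form in one step from two simple partners, no protecting group is needed, and the allyl group reaches C7 by a sigmatropic shift. In step count and convergence this road is better than the chosen one.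
- Weak points: the cation–alkene addition has two outlets, capture by oxygen (A3) or by carbon (a bicyclo[3.2.1]octane skeleton), and several diastereomers, so mixtures are to be expected. Three stereocentres are set in A3 only to be destroyed. The final dehydrogenation of A6 is an oxidation of a molecule holding a free electron-rich phenol and an ortho allyl group, the fragile combination named above.
- Comparison: the chosen plan is a few steps longer, but each intermediate is a single constitutional isomer, and its oxidation is done before the free phenol and the alkene exist.

**Alternative 3:** The C2=C3 bond is cut. Keto ester A8 is the 3,4,5-trimethoxybenzoate of an ortho-hydroxyacetophenone that already carries the allyl, methoxymethoxy and methoxy groups. Low-valent titanium from TiCl3 and zinc dust would couple its ketone and ester carbonyl carbons to give benzofuran A7. Acidic removal of the methoxymethyl group would give 14.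
- Merits: the ketone–ester McMurry closure is an established entry to 2-arylbenzofurans. The furan oxygen is fixed by the phenol from which the ester is made, the fragments are joined by a simple esterification, and no heating is needed at the end. In certainty of the key step this road is better than the chosen one.
- Weak points: the acetophenone fragment is a pentasubstituted arene. It must be made by the same O-allylation and Claisen logic, but on a ring with two phenolic oxygens to tell apart, and then protected. The titanium reagent is used in large excess, its Lewis-acidic chlorides threaten the acetal and the aryl ester, and pinacol coupling and ester cleavage compete. The final acid treatment next to an ortho allyl group invites cyclisation.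
- Comparison: this road is longer, mostly through fragment synthesis. Against its better precedent the chosen plan sets a shorter sequence and a halide-based rescue of its key step from the same ketone.

Key step: step 4

Assumption: ketone 7 is made and used as the racemate, since its only stereocentre is erased when the furan ring becomes aromatic in step 4; the target has no stereocentre.

## Route

Step 1
Reactants: 1 3,4,5-trimethoxybenzonitrile; 2 ethylmagnesium bromide
Product: 4 1-(3,4,5-trimethoxyphenyl)propan-1-one, via bromomagnesium ketimine salt 3 (not isolated)
Conditions: EtMgBr (1.5 equiv), THF, 0 °C to reflux; then 2 M aq. HCl, rt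
Reagents that add atoms: water, O
Why: Grignard addition to an aryl nitrile stops after one addition because the N-magnesio ketimine 3 is not electrophilic; aqueous acid hydrolyses 3 to the ketone, so no over-addition and no separate oxidation arise.

Step 2
Reactants: 5 4-bromo-2-methoxyphenol
Product: 6 4-bromo-2-methoxy-1-(propan-2-yloxy)benzene
Conditions: 2-bromopropane (1.5 equiv), K2CO3, DMF, 50 °C
Reagents that add atoms: 2-bromopropane, CC(C)Br
Why: Williamson ether synthesis on the phenoxide; the aryl bromide is inert to carbonate, and the isopropyl ether is stable to the base, the palladium step and FeCl3 that follow.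

Step 3
Reactants: 4 1-(3,4,5-trimethoxyphenyl)propan-1-one; 6 4-bromo-2-methoxy-1-(propan-2-yloxy)benzene
Product: 7 racemic 2-[3-methoxy-4-(propan-2-yloxy)phenyl]-1-(3,4,5-trimethoxyphenyl)propan-1-one
Conditions: Pd(OAc)2 (2 mol %), Xantphos (3 mol %), NaOtBu (1.3 equiv), toluene, 80 °C
Reagents that add atoms: none
Why: Palladium-catalysed α-arylation of a ketone enolate, for which propiophenones and aryl bromides are the standard partners; Pd(OAc)2 is reduced in the flask to zerovalent palladium, the ketone has a single enolisable position, and a second arylation would have to build a quaternary carbon. The new stereocentre forms as the racemate and is left uncontrolled because step 4 erases it.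

Step 4
Reactants: 7 racemic 2-[3-methoxy-4-(propan-2-yloxy)phenyl]-1-(3,4,5-trimethoxyphenyl)propan-1-one
Product: 8 5-methoxy-3-methyl-6-(propan-2-yloxy)-2-(3,4,5-trimethoxyphenyl)-1-benzofuran
Conditions: FeCl3 (anhydrous, 2.5 equiv), 1,2-dichloroethane, rt to 50 °C, N2
Reagents that add atoms: none
Why: Proposed new method: FeCl3 (trivalent iron) removes one electron from the 3,4-dialkoxyphenyl ring of 7, the more easily oxidised arene because the trimethoxyphenyl ring is conjugated with the carbonyl group; the carbonyl oxygen, as the FeCl3-promoted enol or directly as the ketone lone pair, adds to the ring carbon ortho to the side chain, a second FeCl3 oxidises the cyclohexadienyl radical, and loss of the ring proton and the α-proton gives the aromatic furan with two FeCl2 (divalent iron) and two HCl. The closest known reaction type is the FeCl3-mediated dehydrogenative closure of α-aryl β-keto esters, β-keto nitriles and 1,3-diketones that carry a methoxy group para to the closing carbon; it forms the same O–aryl bond, and what is new is a ketone whose α-carbon bears only a methyl group, so that the enol is not the resting form. The extension rests on the point that the nucleophile need not be the enol: capture of the radical cation by the ketone oxygen gives an oxocarbenium ion that loses its α-hydrogen readily, and FeCl3 as a Lewis acid also raises the enol content. The furan ring closes in a five-membered mode, exo with respect to the attacked C7–C7a π bond and with the developing C2=C3 bond inside the new ring. No stereocentre is formed, and the one in 7 disappears as C3 becomes part of the furan. The step needs site selectivity between the two carbons ortho to the side chain: the future C7a is para to the methoxy group, where the radical cation carries most of its charge, and is unhindered, whereas the future C4 is only ortho to that methoxy group and squeezed between it and the side chain. It also needs ring closure to outrun ether cleavage, which is why O6 carries an isopropyl and not a benzyl group.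

Step 5
Reactants: 8 5-methoxy-3-methyl-6-(propan-2-yloxy)-2-(3,4,5-trimethoxyphenyl)-1-benzofuran
Product: 10 5-methoxy-3-methyl-2-(3,4,5-trimethoxyphenyl)-1-benzofuran-6-ol, via aryloxydichloroborane 9 (not isolated)
Conditions: BCl3 (1 M in CH2Cl2, 2.5 equiv), CH2Cl2, −78 to 0 °C; then H2O
Reagents that add atoms: none
Why: Lewis-acid dealkylation of an aryl isopropyl ether; the secondary alkyl group leaves by ionisation as 2-chloropropane at low temperature, whereas methyl ethers without a chelating carbonyl neighbour would need a slow displacement at methyl. Hydrolysis of 9 on work-up frees the phenol.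

Step 6
Reactants: 10 5-methoxy-3-methyl-2-(3,4,5-trimethoxyphenyl)-1-benzofuran-6-ol; 11 allyl bromide
Product: 12 5-methoxy-3-methyl-6-(prop-2-en-1-yloxy)-2-(3,4,5-trimethoxyphenyl)-1-benzofuran
Conditions: K2CO3, acetone, reflux
Reagents that add atoms: none
Why: Williamson ether synthesis; a phenoxide with carbonate in a polar solvent is alkylated on oxygen by the reactive allylic bromide, and no other acidic site is present.

Step 7
Reactants: 12 5-methoxy-3-methyl-6-(prop-2-en-1-yloxy)-2-(3,4,5-trimethoxyphenyl)-1-benzofuran
Product: 14 5-methoxy-3-methyl-7-(prop-2-en-1-yl)-2-(3,4,5-trimethoxyphenyl)-1-benzofuran-6-ol, via ortho-dienone 13 (not isolated)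
Conditions: N,N-diethylaniline (degassed), 190 °C, Ar
Reagents that add atoms: none
Why: Aromatic Claisen rearrangement; the [3,3] shift delivers the allyl group to C7, the only ortho carbon with hydrogen, and dienone 13 enolises to the phenol. A shift to C5 gives a dienone that can neither enolise nor pass the allyl group to the para carbon C3a, so it reverts; the basic solvent suppresses acid-catalysed addition of the phenol to the alkene.

## Compound list

1 | 3,4,5-trimethoxybenzonitrile | COc1cc(C#N)cc(OC)c1OC | starting material
2 | ethylmagnesium bromide | CC[Mg]Br | starting material
3 | bromomagnesium salt of 1-(3,4,5-trimethoxyphenyl)propan-1-imine | CCC(=N[Mg]Br)c1cc(OC)c(OC)c(OC)c1 | intermediate (not isolated)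
4 | 1-(3,4,5-trimethoxyphenyl)propan-1-one | CCC(=O)c1cc(OC)c(OC)c(OC)c1 | intermediate
5 | 4-bromo-2-methoxyphenol | COc1cc(Br)ccc1O | starting material
6 | 4-bromo-2-methoxy-1-(propan-2-yloxy)benzene | COc1cc(Br)ccc1OC(C)C | intermediate
7 | racemic 2-[3-methoxy-4-(propan-2-yloxy)phenyl]-1-(3,4,5-trimethoxyphenyl)propan-1-one (one enantiomer drawn) | C[C@H](C(=O)c1cc(OC)c(OC)c(OC)c1)c1ccc(OC(C)C)c(OC)c1 | intermediate
8 | 5-methoxy-3-methyl-6-(propan-2-yloxy)-2-(3,4,5-trimethoxyphenyl)-1-benzofuran | Cc1c(-c2cc(OC)c(OC)c(OC)c2)oc2cc(OC(C)C)c(OC)cc12 | intermediate
9 | dichloro{[5-methoxy-3-methyl-2-(3,4,5-trimethoxyphenyl)-1-benzofuran-6-yl]oxy}borane | Cc1c(-c2cc(OC)c(OC)c(OC)c2)oc2cc(OB(Cl)Cl)c(OC)cc12 | intermediate (not isolated)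
10 | 5-methoxy-3-methyl-2-(3,4,5-trimethoxyphenyl)-1-benzofuran-6-ol | Cc1c(-c2cc(OC)c(OC)c(OC)c2)oc2cc(O)c(OC)cc12 | intermediate
11 | allyl bromide (3-bromoprop-1-ene) | C=CCBr | starting material
12 | 5-methoxy-3-methyl-6-(prop-2-en-1-yloxy)-2-(3,4,5-trimethoxyphenyl)-1-benzofuran | C=CCOc1cc2oc(-c3cc(OC)c(OC)c(OC)c3)c(C)c2cc1OC | intermediate
13 | racemic 5-methoxy-3-methyl-7-(prop-2-en-1-yl)-2-(3,4,5-trimethoxyphenyl)-1-benzofuran-6(7H)-one (one enantiomer drawn) | C=CC[C@H]1C(=O)C(OC)=CC2=C1OC(-c3cc(OC)c(OC)c(OC)c3)=C2C | intermediate (not isolated)
14 | 5-methoxy-3-methyl-7-(prop-2-en-1-yl)-2-(3,4,5-trimethoxyphenyl)-1-benzofuran-6-ol (CNP0110777.0) | C=CCc1c(O)c(OC)cc2c(C)c(-c3cc(OC)c(OC)c(OC)c3)oc12 | target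

## Step count and risk

Total step count: 7. Longest linear sequence: 6 steps (step 1 or step 2, then steps 3 to 7).

**Step 4 (key step, carries the label).** Three things may go wrong.
- Because the enol of 7 is not populated, ring closure may lose to intermolecular aryl–aryl coupling of the radical cation at the same carbon.
- The radical cation may lose its benzylic proton, which would lead to dehydrogenation or chlorination of the side chain.
- Product 8 is more electron-rich than 7 and lacks the deactivating acyl group of the known cases, so it may be oxidised further.

The fallback keeps the bond but brings back the halide; it sets out from 7 and returns at 8. NBS in MeCN at 0 °C should brominate the dialkoxyphenyl ring of 7 at the carbon para to methoxy and ortho to the side chain, the usual site for 4-alkyl-1,2-dialkoxybenzenes. This gives racemic 2-[2-bromo-5-methoxy-4-(propan-2-yloxy)phenyl]-1-(3,4,5-trimethoxyphenyl)propan-1-one F1; the carbonyl-deactivated trimethoxyphenyl ring should react more slowly. CuI (10 mol %) with K3PO4 in DMF at 105 °C then closes the ring by intramolecular O-arylation of the ketone enolate, a known route from 2-haloaryl ketones to benzofurans, and gives 8.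

**Step 3.** Aldol self-condensation of 4 under NaOtBu, reduction of the C–Br bond of 6, or slow oxidative addition of the electron-rich bromide may lower conversion. The fallback reverses the polarity of the coupling; it sets out from 4 and 6 and returns at 7. CuBr2 in EtOAc/CHCl3 at reflux brominates 4 at the α-carbon to give racemic 2-bromo-1-(3,4,5-trimethoxyphenyl)propan-1-one F2. Bromide 6 is converted with Mg in THF and then ZnCl2 into chloro[3-methoxy-4-(propan-2-yloxy)phenyl]zinc F3. A nickel-catalysed Negishi coupling of the secondary α-bromo ketone with the arylzinc reagent (NiCl2(MeOCH2CH2OMe), a bis(oxazolinyl)pyridine ligand, glyme/THF, −30 °C) joins them to 7; this coupling is known for α-bromopropiophenones.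

**Step 5.** BCl3 may also remove a methyl group, either the C5 methoxy next to the coordinated oxygen or the central methoxy of the trimethoxyphenyl ring. The departing isopropyl cation may also alkylate the electron-rich ring. The fallback changes the protecting group to one removed without a Lewis acid; it sets out from 5 and returns at 10.
- Benzyl bromide and K2CO3 in DMF give 1-(benzyloxy)-4-bromo-2-methoxybenzene F4.
- Arylation of 4 under the conditions of step 3 gives racemic 2-[4-(benzyloxy)-3-methoxyphenyl]-1-(3,4,5-trimethoxyphenyl)propan-1-one F5.
- The ring is closed through the halide, since a benzyl ether is less safe towards FeCl3: NBS in MeCN gives racemic 2-[4-(benzyloxy)-2-bromo-5-methoxyphenyl]-1-(3,4,5-trimethoxyphenyl)propan-1-one F6, and CuI with K3PO4 in DMF gives 6-(benzyloxy)-5-methoxy-3-methyl-2-(3,4,5-trimethoxyphenyl)-1-benzofuran F7.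
- Hydrogenolysis (H2, palladium metal on carbon, EtOAc, rt) then gives 10.

**Step 7.** At 190 °C the electron-rich free phenol may decompose, the new ortho-allylphenol may cyclise to a 2-methyl-2,3-dihydrofuran, or the double bond may move into conjugation. The fallback makes the C7–allyl bond by cross-coupling and not by rearrangement; it sets out from 10 and returns at 14. NBS (1 equiv) in CH2Cl2 at −40 °C should brominate 10 at C7, the only free position ortho to the hydroxyl group, to give 7-bromo-5-methoxy-3-methyl-2-(3,4,5-trimethoxyphenyl)-1-benzofuran-6-ol F8. Stille coupling with allyltributylstannane (Pd(PPh3)4, DMF, 90 °C) then gives 14.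

## Further compounds

F1 | step 4 | racemic 2-[2-bromo-5-methoxy-4-(propan-2-yloxy)phenyl]-1-(3,4,5-trimethoxyphenyl)propan-1-one (one enantiomer drawn) | C[C@H](C(=O)c1cc(OC)c(OC)c(OC)c1)c1cc(OC)c(OC(C)C)cc1Br
F2 | step 3 | racemic 2-bromo-1-(3,4,5-trimethoxyphenyl)propan-1-one (one enantiomer drawn) | C[C@H](Br)C(=O)c1cc(OC)c(OC)c(OC)c1
F3 | step 3 | chloro[3-methoxy-4-(propan-2-yloxy)phenyl]zinc | COc1cc([Zn]Cl)ccc1OC(C)C
F4 | step 5 | 1-(benzyloxy)-4-bromo-2-methoxybenzene | COc1cc(Br)ccc1OCc1ccccc1
F5 | step 5 | racemic 2-[4-(benzyloxy)-3-methoxyphenyl]-1-(3,4,5-trimethoxyphenyl)propan-1-one (one enantiomer drawn) | C[C@H](C(=O)c1cc(OC)c(OC)c(OC)c1)c1ccc(OCc2ccccc2)c(OC)c1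
F6 | step 5 | racemic 2-[4-(benzyloxy)-2-bromo-5-methoxyphenyl]-1-(3,4,5-trimethoxyphenyl)propan-1-one (one enantiomer drawn) | C[C@H](C(=O)c1cc(OC)c(OC)c(OC)c1)c1cc(OC)c(OCc2ccccc2)cc1Br
F7 | step 5 | 6-(benzyloxy)-5-methoxy-3-methyl-2-(3,4,5-trimethoxyphenyl)-1-benzofuran | Cc1c(-c2cc(OC)c(OC)c(OC)c2)oc2cc(OCc3ccccc3)c(OC)cc12
F8 | step 7 | 7-bromo-5-methoxy-3-methyl-2-(3,4,5-trimethoxyphenyl)-1-benzofuran-6-ol | Cc1c(-c2cc(OC)c(OC)c(OC)c2)oc2c(Br)c(O)c(OC)cc12
A1 | alternative 1 | 2-allyl-3-isopropoxy-4-methoxy-6-[(E)-1-(3,4,5-trimethoxyphenyl)prop-1-en-2-yl]phenol | C=CCc1c(OC(C)C)c(OC)cc(/C(C)=C/c2cc(OC)c(OC)c(OC)c2)c1O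
A2 | alternative 1 | racemic 2-allyl-3-isopropoxy-4-methoxy-4-[(1E,3E)-3-methyl-4-(3,4,5-trimethoxyphenyl)buta-1,3-dien-1-yl]cyclobut-2-en-1-one (one enantiomer drawn) | C=CCC1=C(OC(C)C)[C@](OC)(/C=C/C(C)=C/c2cc(OC)c(OC)c(OC)c2)C1=O
A3 | alternative 2 | racemic 3a-allyl-5-methoxy-3-methyl-2-(3,4,5-trimethoxyphenyl)-3,3a-dihydro-1-benzofuran-6(2H)-one, 2,3-trans, 3-methyl cis to 3a-allyl (one enantiomer drawn) | C=CC[C@]12C=C(OC)C(=O)C=C1O[C@@H](c1cc(OC)c(OC)c(OC)c1)[C@@H]2C
A4 | alternative 2 | 2-allyl-4,4,5-trimethoxycyclohexa-2,5-dien-1-one | C=CCC1=CC(OC)(OC)C(OC)=CC1=O
A5 | alternative 2 | (E)-isoelemicin, 1,2,3-trimethoxy-5-[(E)-prop-1-en-1-yl]benzene | C/C=C/c1cc(OC)c(OC)c(OC)c1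
A6 | alternative 2 | racemic trans-7-allyl-5-methoxy-3-methyl-2-(3,4,5-trimethoxyphenyl)-2,3-dihydro-1-benzofuran-6-ol (one enantiomer drawn) | C=CCc1c(O)c(OC)cc2c1O[C@@H](c1cc(OC)c(OC)c(OC)c1)[C@@H]2C
A7 | alternative 3 | 7-allyl-5-methoxy-6-(methoxymethoxy)-3-methyl-2-(3,4,5-trimethoxyphenyl)-1-benzofuran | C=CCc1c(OCOC)c(OC)cc2c(C)c(-c3cc(OC)c(OC)c(OC)c3)oc12
A8 | alternative 3 | 2-acetyl-6-allyl-4-methoxy-5-(methoxymethoxy)phenyl 3,4,5-trimethoxybenzoate | C=CCc1c(OCOC)c(OC)cc(C(C)=O)c1OC(=O)c1cc(OC)c(OC)c(OC)c1
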